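**Retrosynthetic overview**
1. Target 18 ⇐ global desilylation of 17 ⇐ ester of oxolane alcohol 12 with silylated caffeic acid 16 (16 ⇐ Heck coupling of acrylic acid with bromocatechol bis-silyl ether 14).
2. Oxolane ring (formed last) ⇐ lactone 10 reduced to a triol, then acid closure through the benzylic cation, aryl trans to CH2OH.
3. 10 ⇐ anti-selective aldol of (S)-lactone 9 with aldehyde 5.
4. Lactone ring (formed first) ⇐ enantioselective carbonylative ring expansion of the prochiral oxetane 8, four- to five-membered (key step).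
5. 8 ⇐ hydroboration/Suzuki coupling of 3-methylideneoxetane with aryl bromide 4; all three arenes come from catechol.

Assumption: the sense of induction of the new carbonylation catalyst must be found by experiment; whichever antipode of the ligand gives the (S)-lactone is used.
Abbreviations: TIPS = tri(propan-2-yl)silyl; TBS = tert-butyl(dimethyl)silyl.

**Step 1**
Reactants: 1 catechol (benzene-1,2-diol)
Product: 2 guaiacol (2-methoxyphenol)
Conditions: MeI (1.0 equiv), K2CO3 (1.0 equiv), acetone, reflux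
Reagents that add atoms: iodomethane, CI
Why: Williamson mono-O-methylation; unreacted catechol (water-soluble) and over-methylated veratrole (not base-soluble) are removed by extraction.

**Step 2**
Reactants: 2 guaiacol
Product: 4 (4-bromo-2-methoxyphenoxy)-TIPS-silane, via 4-bromo-2-methoxyphenol 3 (not isolated)
Conditions: NBS (1.0 equiv), DMF, 0 °C; then imidazole, i-Pr3SiCl, rt
Reagents that add atoms: N-bromosuccinimide, O=C1CCC(=O)N1Br; chlorotri(propan-2-yl)silane, CC(C)[Si](Cl)(C(C)C)C(C)C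
Why: electrophilic aromatic bromination goes para to the free hydroxyl (the strongest director), and the phenol is then silylated in the same flask.

**Step 3**
Reactants: 4 (4-bromo-2-methoxyphenoxy)-TIPS-silane
Product: 5 3-methoxy-4-(TIPS-oxy)benzaldehyde
Conditions: n-BuLi, THF, −78 °C; DMF; H2O
Reagents that add atoms: N,N-dimethylformamide, CN(C)C=O
Why: bromine–lithium exchange followed by Bouveault formylation; the aryl silyl ether is inert at −78 °C.

**Step 4**
Reactants: 6 3-methylideneoxetane; 4 (4-bromo-2-methoxyphenoxy)-TIPS-silane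
Product: 8 3-{[3-methoxy-4-(TIPS-oxy)phenyl]methyl}oxetane, via 9-(oxetan-3-ylmethyl)-9-borabicyclo[3.3.1]nonane 7 (not isolated)
Conditions: 6, 9-BBN, THF, 0 °C → rt; then 4, Pd(dppf)Cl2 (3 mol %, dppf = 1,1′-bis(diphenylphosphino)ferrocene), 3 M aq. K3PO4, 60 °C
Reagents that add atoms: none
Why: anti-Markovnikov hydroboration of the 1,1-disubstituted alkene followed by B-alkyl Suzuki–Miyaura coupling; the oxetane is stable to base.

**Step 5**
Reactants: 8 3-{[3-methoxy-4-(TIPS-oxy)phenyl]methyl}oxetane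
Product: 9 (4S)-4-{[3-methoxy-4-(TIPS-oxy)phenyl]methyl}oxolan-2-one
Conditions: [(salen)Cr(THF)2][Co(CO)4] (5 mol %, the antipode that leads to the 4S lactone; salen = N,N′-bis(3,5-di-tert-butylsalicylidene)-trans-cyclohexane-1,2-diamine dianion), CO (60 bar), DME, 50 °C
Reagents that add atoms: carbon monoxide, [C-]#[O+]
Why: Proposed new method: the cationic trivalent-chromium salen Lewis acid binds the oxetane oxygen and, in its C2-symmetric pocket, exposes one of the two enantiotopic O–CH2 carbons to SN2 attack by [Co(CO)4]− (cobalt in the formal oxidation state minus one); CO insertion into the alkyl–cobalt bond and closure of the chromium-bound alkoxide onto the acylcobalt give the five-membered lactone and return the ion pair, so the C4 stereocentre is set by catalyst-controlled desymmetrisation without breaking a bond at that carbon; the closest known reaction type is the achiral Lewis acid/tetracarbonylcobaltate carbonylative ring expansion of oxetanes to γ-butyrolactones, together with the enantioselective carbonylation of meso-epoxides by chiral salen-metal tetracarbonylcobaltates and chiral-acid desymmetrisation of 3-substituted oxetanes.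

**Step 6**
Reactants: 9 (4S)-4-{[3-methoxy-4-(TIPS-oxy)phenyl]methyl}oxolan-2-one; 5 3-methoxy-4-(TIPS-oxy)benzaldehyde
Product: 10 (3R,4S)-3-{hydroxy[3-methoxy-4-(TIPS-oxy)phenyl]methyl}-4-{[3-methoxy-4-(TIPS-oxy)phenyl]methyl}oxolan-2-one (both carbinol epimers)
Conditions: LiN(SiMe3)2, THF, −78 °C; then 5, −78 °C; AcOH quench at −78 °C
Reagents that add atoms: none
Why: aldol addition of the lithium lactone enolate; the aldehyde approaches the face opposite the C4 benzyl group, which sets C3 trans (3R), and the carbinol centre forms as a mixture that is erased in step 7.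

**Step 7**
Reactants: 10 the aldol lactone
Product: 12 [(2R,3S,4S)-2-[3-methoxy-4-(TIPS-oxy)phenyl]-4-{[3-methoxy-4-(TIPS-oxy)phenyl]methyl}oxolan-3-yl]methanol, via silylated triol 11 (not isolated)
Conditions: LiBH4, THF, 0 °C → rt; then 1 M aq. HCl, rt
Reagents that add atoms: none
Why: hydride reduction of the lactone, then SN1 cycloetherification: acid ionises the p-silyloxybenzylic alcohol and the cation is captured by the primary hydroxyl on the benzyl-bearing arm (the only five-membered ether possible); both carbinol epimers converge to the 2,3-trans ring with aryl anti to CH2OH (C2 = R), while the trans lactone substituents become the 3,4-cis pair of the new ring.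

**Step 8**
Reactants: 1 catechol
Product: 14 4-bromo-1,2-bis(TBS-oxy)benzene, via 4-bromocatechol 13 (not isolated)
Conditions: NBS (1.0 equiv), MeCN, −20 → 0 °C; then imidazole, t-BuMe2SiCl, rt
Reagents that add atoms: N-bromosuccinimide, O=C1CCC(=O)N1Br; tert-butylchlorodimethylsilane, CC(C)(C)[Si](C)(C)Cl
Why: electrophilic aromatic bromination para to a hydroxyl (position 4), then double silylation of the air-sensitive bromocatechol in the same flask.

**Step 9**
Reactants: 14 4-bromo-1,2-bis(TBS-oxy)benzene; 15 acrylic acid (prop-2-enoic acid)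
Product: 16 (2E)-3-[3,4-bis(TBS-oxy)phenyl]prop-2-enoic acid
Conditions: Pd(OAc)2 (3 mol %), P(o-tol)3 (6 mol %), Et3N, MeCN, 80 °C
Reagents that add atoms: none
Why: Mizoroki–Heck reaction; syn insertion and syn β-hydride elimination give the E-cinnamic acid.

**Step 10**
Reactants: 12 the oxolane alcohol; 16 the silylated caffeic acid
Product: 17 [(2R,3S,4S)-2-[3-methoxy-4-(TIPS-oxy)phenyl]-4-{[3-methoxy-4-(TIPS-oxy)phenyl]methyl}oxolan-3-yl]methyl (2E)-3-[3,4-bis(TBS-oxy)phenyl]prop-2-enoate
Conditions: DCC, DMAP (cat.), CH2Cl2, 0 °C → rt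
Reagents that add atoms: none
Why: Steglich esterification of the only free hydroxyl; no stereocentre is touched.

**Step 11**
Reactants: 17 the fully silylated ester
Product: 18 [(2R,3S,4S)-2-(4-hydroxy-3-methoxyphenyl)-4-[(4-hydroxy-3-methoxyphenyl)methyl]oxolan-3-yl]methyl (2E)-3-(3,4-dihydroxyphenyl)prop-2-enoate
Conditions: Bu4NF (4.4 equiv), AcOH (4.4 equiv), THF, 0 °C
Reagents that add atoms: none
Why: fluoride cleavage of the four aryl silyl ethers (driven by Si–F bond formation); the acetic acid buffer keeps the cinnamate ester, the catechol and the benzylic ether intact.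

**Compound list**
1 | catechol (benzene-1,2-diol) | Oc1ccccc1O | starting material
2 | guaiacol (2-methoxyphenol) | COc1ccccc1O | intermediate
3 | 4-bromo-2-methoxyphenol | COc1cc(Br)ccc1O | intermediate
4 | (4-bromo-2-methoxyphenoxy)-TIPS-silane | COc1cc(Br)ccc1O[Si](C(C)C)(C(C)C)C(C)C | intermediate
5 | 3-methoxy-4-(TIPS-oxy)benzaldehyde | COc1cc(C=O)ccc1O[Si](C(C)C)(C(C)C)C(C)C | intermediate
6 | 3-methylideneoxetane | C=C1COC1 | starting material
7 | 9-(oxetan-3-ylmethyl)-9-borabicyclo[3.3.1]nonane | C(C1COC1)B1C2CCCC1CCC2 | intermediate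
8 | 3-{[3-methoxy-4-(TIPS-oxy)phenyl]methyl}oxetane | COc1cc(CC2COC2)ccc1O[Si](C(C)C)(C(C)C)C(C)C | intermediate
9 | (4S)-4-{[3-methoxy-4-(TIPS-oxy)phenyl]methyl}oxolan-2-one | COc1cc(C[C@@H]2COC(=O)C2)ccc1O[Si](C(C)C)(C(C)C)C(C)C | intermediate
10 | (3R,4S)-3-{hydroxy[3-methoxy-4-(TIPS-oxy)phenyl]methyl}-4-{[3-methoxy-4-(TIPS-oxy)phenyl]methyl}oxolan-2-one, both carbinol epimers | COc1cc(C[C@@H]2COC(=O)[C@H]2C(O)c2ccc(O[Si](C(C)C)(C(C)C)C(C)C)c(OC)c2)ccc1O[Si](C(C)C)(C(C)C)C(C)C | intermediate
11 | (2S,3S)-2-{hydroxy[3-methoxy-4-(TIPS-oxy)phenyl]methyl}-3-{[3-methoxy-4-(TIPS-oxy)phenyl]methyl}butane-1,4-diol, both carbinol epimers | COc1cc(C[C@H](CO)[C@@H](CO)C(O)c2ccc(O[Si](C(C)C)(C(C)C)C(C)C)c(OC)c2)ccc1O[Si](C(C)C)(C(C)C)C(C)C | intermediate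
12 | [(2R,3S,4S)-2-[3-methoxy-4-(TIPS-oxy)phenyl]-4-{[3-methoxy-4-(TIPS-oxy)phenyl]methyl}oxolan-3-yl]methanol | COc1cc(C[C@@H]2CO[C@@H](c3ccc(O[Si](C(C)C)(C(C)C)C(C)C)c(OC)c3)[C@@H]2CO)ccc1O[Si](C(C)C)(C(C)C)C(C)C | intermediate
13 | 4-bromocatechol (4-bromobenzene-1,2-diol) | Oc1ccc(Br)cc1O | intermediate
14 | 4-bromo-1,2-bis(TBS-oxy)benzene | CC(C)(C)[Si](C)(C)Oc1ccc(Br)cc1O[Si](C)(C)C(C)(C)C | intermediate
15 | acrylic acid (prop-2-enoic acid) | C=CC(=O)O | starting material
16 | (2E)-3-[3,4-bis(TBS-oxy)phenyl]prop-2-enoic acid | CC(C)(C)[Si](C)(C)Oc1ccc(/C=C/C(=O)O)cc1O[Si](C)(C)C(C)(C)C | intermediate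
17 | [(2R,3S,4S)-2-[3-methoxy-4-(TIPS-oxy)phenyl]-4-{[3-methoxy-4-(TIPS-oxy)phenyl]methyl}oxolan-3-yl]methyl (2E)-3-[3,4-bis(TBS-oxy)phenyl]prop-2-enoate | COc1cc(C[C@@H]2CO[C@@H](c3ccc(O[Si](C(C)C)(C(C)C)C(C)C)c(OC)c3)[C@@H]2COC(=O)/C=C/c2ccc(O[Si](C)(C)C(C)(C)C)c(O[Si](C)(C)C(C)(C)C)c2)ccc1O[Si](C(C)C)(C(C)C)C(C)C | intermediate
18 | [(2R,3S,4S)-2-(4-hydroxy-3-methoxyphenyl)-4-[(4-hydroxy-3-methoxyphenyl)methyl]oxolan-3-yl]methyl (2E)-3-(3,4-dihydroxyphenyl)prop-2-enoate | COc1cc(C[C@@H]2CO[C@@H](c3ccc(O)c(OC)c3)[C@@H]2COC(=O)/C=C/c2ccc(O)c(O)c2)ccc1O | target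

**Step count and risk**
Total steps: 11 (steps 2, 4, 7 and 8 are one-flask operations counted once each).
Longest linear sequence: 8 steps (1, 2, 4, 5, 6, 7, 10, 11).

The three steps most likely to fail:

Step 5 (the proposed new carbonylative desymmetrisation; risks are low enantioselectivity and oxetane oligomerisation). The fallback uses known chemistry, sets out from 4 and comes back at 9. Bromine–lithium exchange on 4 (n-BuLi, THF, −78 °C), then CuBr·SMe2 (cat.) and allyl bromide, gives 2-methoxy-4-(prop-2-en-1-yl)-1-(TIPS-oxy)benzene F1. Cycloaddition with dichloroketene (Cl3CCOCl, Zn dust, Et2O) gives racemic 2,2-dichloro-3-{[3-methoxy-4-(TIPS-oxy)phenyl]methyl}cyclobutan-1-one F2. Zn dust in AcOH removes both chlorines to give the prochiral 3-{[3-methoxy-4-(TIPS-oxy)phenyl]methyl}cyclobutan-1-one F3. A desymmetrising Baeyer–Villiger oxidation of F3 (aqueous H2O2 with a chiral BINOL-derived phosphoric acid, or a Baeyer–Villiger monooxygenase chosen for the (S) sense) then gives lactone 9.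

Step 7 (one-flask reduction and cationic ring closure; risks are Friedel–Crafts closure onto the second arene to an aryltetralin and incomplete trans selectivity). The fallback sets out from 10 and comes back at 12, and replaces the cation by a quinone methide. Compound 10 is reduced with LiBH4 and triol 11 is isolated. Bu4NF/AcOH removes both silyl groups to give (2S,3S)-2-[hydroxy(4-hydroxy-3-methoxyphenyl)methyl]-3-[(4-hydroxy-3-methoxyphenyl)methyl]butane-1,4-diol F4. In dilute aqueous acid at rt this free phenol loses water through a p-quinone methide, which the primary hydroxyl traps by 1,6-oxa-Michael addition, as known for the enantiomeric natural series, to give (−)-lariciresinol F5. Phenoxide-selective silylation (i-Pr3SiCl, K2CO3, DMF, 0 °C) returns 12.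

Step 9 (Heck coupling of free acrylic acid with an electron-rich bromide that carries base-sensitive aryl silyl ethers). The fallback sets out from 12 (with 14) and comes back at 17, moving the C–C coupling onto the ester. Alcohol 12 is acylated with acryloyl chloride (Et3N, CH2Cl2, 0 °C) to give [(2R,3S,4S)-2-[3-methoxy-4-(TIPS-oxy)phenyl]-4-{[3-methoxy-4-(TIPS-oxy)phenyl]methyl}oxolan-3-yl]methyl prop-2-enoate F6. Heck coupling of F6 with 14 under mild conditions (the zerovalent palladium complex Pd(P(t-Bu)3)2, Cy2NMe, dioxane, 60 °C) gives 17 directly, so steps 9 and 10 drop out.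

**Further compounds**
F1 | step 5 | 2-methoxy-4-(prop-2-en-1-yl)-1-(TIPS-oxy)benzene | C=CCc1ccc(O[Si](C(C)C)(C(C)C)C(C)C)c(OC)c1
F2 | step 5 | racemic 2,2-dichloro-3-{[3-methoxy-4-(TIPS-oxy)phenyl]methyl}cyclobutan-1-one | COc1cc(CC2CC(=O)C2(Cl)Cl)ccc1O[Si](C(C)C)(C(C)C)C(C)C
F3 | step 5 | 3-{[3-methoxy-4-(TIPS-oxy)phenyl]methyl}cyclobutan-1-one | COc1cc(CC2CC(=O)C2)ccc1O[Si](C(C)C)(C(C)C)C(C)C
F4 | step 7 | (2S,3S)-2-[hydroxy(4-hydroxy-3-methoxyphenyl)methyl]-3-[(4-hydroxy-3-methoxyphenyl)methyl]butane-1,4-diol, both carbinol epimers | COc1cc(C[C@H](CO)[C@@H](CO)C(O)c2ccc(O)c(OC)c2)ccc1O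
F5 | step 7 | (−)-lariciresinol, 4-[(2R,3S,4S)-4-[(4-hydroxy-3-methoxyphenyl)methyl]-3-(hydroxymethyl)oxolan-2-yl]-2-methoxyphenol | COc1cc(C[C@@H]2CO[C@@H](c3ccc(O)c(OC)c3)[C@@H]2CO)ccc1O
F6 | step 9 | [(2R,3S,4S)-2-[3-methoxy-4-(TIPS-oxy)phenyl]-4-{[3-methoxy-4-(TIPS-oxy)phenyl]methyl}oxolan-3-yl]methyl prop-2-enoate | COc1cc(C[C@@H]2CO[C@@H](c3ccc(O[Si](C(C)C)(C(C)C)C(C)C)c(OC)c3)[C@@H]2COC(=O)C=C)ccc1O[Si](C(C)C)(C(C)C)C(C)C
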